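**Plan**
1. Retrosynthesis: the two acetates go back to the diol; ring B is cut at C5–C6 and at the C7=C8 double bond, which removes a two-carbon unit (C6–C7) and leaves a C5 radical on ring A and a methyl ketone at C8; C9–C10 is then cut to a ring A ketone enolate and an allylic carbonate.
2. Enabling feature: C5 is a lone CH between the quaternary carbons C4 and C10 and lies 1,4 to the methyl-bearing alkene carbon C8 (through C10–C9), so ring B (C5–C6–C7–C8–C9–C10) is one radical addition plus one Wittig closure away from a monocyclic ring A keto alcohol.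
3. Forward: geraniol gives the side-chain carbonate (steps 1–6); silylated (4R)-actinol and the carbonate are joined at C9–C10 by Ir-catalysed branched allylation (step 8); the C5 ketone becomes an oxalate and the vinyl group a methyl ketone (steps 9–12); ring B closes in step 13; desilylation and acetylation finish.
4. Stereochemistry: C2 comes from (4R,6R)-actinol; C9 and the quaternary C10 from the chiral Ir catalyst, reinforced by C2; C5 from attack on the radical anti to the axial C9 branch in the ring A chair anchored by the equatorial C2 silyl ether; 13E from geraniol; the position of the ring alkene is fixed by the Wittig closure.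

Key step: step 13

Remark: labdane numbering (C1–C20) is used for all intermediates; (4R,6R)-actinol, an industrial carotenoid intermediate, is taken as a purchasable chiral-pool ketone (its C6 centre is erased on enolisation).
Remark: the ligand antipode in step 8 is assigned by analogy with the usual facial model of Ir–phosphoramidite allylations; it would be checked on a model ketone before scale-up.

**Step 1**
Reactants: 1 geraniol; 2 tert-butyl(chloro)diphenylsilane
Product: 3 geranyl tert-butyldiphenylsilyl ether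
Conditions: imidazole, DMF, 0 °C to rt
Reagents that add atoms: tert-butyl(chloro)diphenylsilane, CC(C)(C)[Si](Cl)(c1ccccc1)c1ccccc1
Why: Standard imidazole-promoted silylation of a primary allylic alcohol; the TBDPS ether is chosen to survive periodic acid, the hydride reductions and the Wacker step.

**Step 2**
Reactants: 3 geranyl tert-butyldiphenylsilyl ether; 4 3-chloroperoxybenzoic acid
Product: 5 6,7-epoxygeranyl tert-butyldiphenylsilyl ether (racemic at the epoxide)
Conditions: mCPBA (1.0 equiv), NaHCO3, CH2Cl2, −20 to 0 °C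
Reagents that add atoms: 3-chloroperoxybenzoic acid, OOC(=O)c1cccc(Cl)c1
Why: Prilezhaev epoxidation should prefer the distal 6,7-alkene because the 2,3-alkene is deactivated by the allylic oxygen; the epoxide stereocentre is destroyed in step 3.

**Step 3**
Reactants: 5 6,7-epoxygeranyl tert-butyldiphenylsilyl ether
Product: 6 (4E)-6-[(tert-butyldiphenylsilyl)oxy]-4-methylhex-4-enal
Conditions: H5IO6, THF/Et2O, 0 °C
Reagents that add atoms: none
Why: Periodic acid opens the epoxide at the tertiary carbon and cleaves the glycol (Malaprade-type cleavage) to the aldehyde and acetone without touching the remaining trisubstituted alkene.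

**Step 4**
Reactants: 6 (4E)-6-[(tert-butyldiphenylsilyl)oxy]-4-methylhex-4-enal; 7 ethyl (triphenylphosphoranylidene)acetate
Product: 8 ethyl (2E,6E)-8-[(tert-butyldiphenylsilyl)oxy]-6-methylocta-2,6-dienoate
Conditions: CH2Cl2, rt
Reagents that add atoms: ethyl (triphenylphosphoranylidene)acetate, CCOC(=O)C=P(c1ccccc1)(c1ccccc1)c1ccccc1
Why: Wittig olefination with a stabilised ylide should give the (2E)-enoate.

**Step 5**
Reactants: 8 ethyl (2E,6E)-8-[(tert-butyldiphenylsilyl)oxy]-6-methylocta-2,6-dienoate
Product: 9 (2E,6E)-8-[(tert-butyldiphenylsilyl)oxy]-6-methylocta-2,6-dien-1-ol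
Conditions: i-Bu2AlH (2.2 equiv), CH2Cl2, −78 °C; aq. KNaC4H4O6 work-up
Reagents that add atoms: none
Why: 1,2-Reduction of the enoate by i-Bu2AlH at low temperature gives the (E)-allylic alcohol and leaves the silyl ether alone.

**Step 6**
Reactants: 9 (2E,6E)-8-[(tert-butyldiphenylsilyl)oxy]-6-methylocta-2,6-dien-1-ol; 10 methyl chloroformate
Product: 11 (2E,6E)-8-[(tert-butyldiphenylsilyl)oxy]-6-methylocta-2,6-dien-1-yl methyl carbonate
Conditions: pyridine, CH2Cl2, 0 °C
Reagents that add atoms: methyl chloroformate, COC(=O)Cl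
Why: Acylation gives the linear (E)-allylic methyl carbonate, the usual electrophile for iridium-catalysed allylic substitution.

**Step 7**
Reactants: 12 (4R,6R)-4-hydroxy-2,2,6-trimethylcyclohexan-1-one (actinol); 13 tert-butyl(chloro)dimethylsilane
Product: 14 (4R,6R)-4-[(tert-butyldimethylsilyl)oxy]-2,2,6-trimethylcyclohexan-1-one
Conditions: imidazole, DMF, rt
Reagents that add atoms: tert-butyl(chloro)dimethylsilane, CC(C)(C)[Si](C)(C)Cl
Why: Silylation of the secondary alcohol protects C2–O and provides the bulky equatorial anchor that later fixes the ring A chair.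

**Step 8**
Reactants: 14 (4R,6R)-4-[(tert-butyldimethylsilyl)oxy]-2,2,6-trimethylcyclohexan-1-one; 11 (2E,6E)-8-[(tert-butyldiphenylsilyl)oxy]-6-methylocta-2,6-dien-1-yl methyl carbonate
Product: 16 (2S,4S)-4-[(tert-butyldimethylsilyl)oxy]-2-[(3R,6E)-8-[(tert-butyldiphenylsilyl)oxy]-6-methylocta-1,6-dien-3-yl]-2,6,6-trimethylcyclohexan-1-one, via potassium enolate 15 (not isolated)
Conditions: KN(SiMe3)2, THF, −78 to 0 °C; then 11, [Ir(cod)Cl]2 (2 mol%), (Sa,S,S)-phosphoramidite from (S)-BINOL and bis[(S)-1-(2-methoxyphenyl)ethyl]amine (4 mol%, pre-activated with n-PrNH2), THF, 0 °C to rt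
Reagents that add atoms: none
Why: Iridium-catalysed enantio- and diastereoselective allylic alkylation of a cyclic ketone enolate (branched-selective Tsuji–Trost-type reaction) attacks the substituted allyl terminus, so C9 (catalyst control) and the quaternary C10 form together, the enolate face being set by the ligand and reinforced by chair-like axial attack trans to the pseudo-equatorial C2 silyloxy group.

**Step 9**
Reactants: 16 (2S,4S)-4-[(tert-butyldimethylsilyl)oxy]-2-[(3R,6E)-8-[(tert-butyldiphenylsilyl)oxy]-6-methylocta-1,6-dien-3-yl]-2,6,6-trimethylcyclohexan-1-one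
Product: 17 (1S,2S,4S)-4-[(tert-butyldimethylsilyl)oxy]-2-[(3R,6E)-8-[(tert-butyldiphenylsilyl)oxy]-6-methylocta-1,6-dien-3-yl]-2,6,6-trimethylcyclohexan-1-ol (C5 alcohol; expected epimer drawn)
Conditions: LiAlH4, THF, 0 to 40 °C
Reagents that add atoms: none
Why: LiAlH4 is small enough to reduce the 2,2,6,6-tetrasubstituted ketone, hydride should arrive anti to the C9 branch, and the C5 configuration is immaterial because C5 becomes a radical in step 13.

**Step 10**
Reactants: 17 C5 alcohol; 18 methyl chlorooxoacetate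
Product: 19 (1S,2S,4S)-4-[(tert-butyldimethylsilyl)oxy]-2-[(3R,6E)-8-[(tert-butyldiphenylsilyl)oxy]-6-methylocta-1,6-dien-3-yl]-2,6,6-trimethylcyclohexyl methyl oxalate
Conditions: Et3N, DMAP (cat.), CH2Cl2, 0 °C to rt
Reagents that add atoms: methyl chlorooxoacetate, COC(=O)C(=O)Cl
Why: DMAP-catalysed O-acylation with the very electrophilic oxalyl chloride should tolerate the hindered secondary alcohol and installs the oxalate radical precursor.

**Step 11**
Reactants: 19 vinyl methyl oxalate; 20 water
Product: 21 (1S,2S,4S)-4-[(tert-butyldimethylsilyl)oxy]-2-[(3S,6E)-8-[(tert-butyldiphenylsilyl)oxy]-6-methyl-2-oxooct-6-en-3-yl]-2,6,6-trimethylcyclohexyl methyl oxalate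
Conditions: PdCl2 (10 mol%), Cu(OAc)2 (20 mol%), O2 (1 atm), DMA/H2O 7:1, rt
Reagents that add atoms: water, O
Why: Tsuji–Wacker oxidation (Markovnikov oxypalladation) converts only the monosubstituted alkene into the C8 methyl ketone, and the acetate-buffered medium spares the silyl ethers and the oxalate.

**Step 12**
Reactants: 21 keto methyl oxalate; 22 caesium hydroxide monohydrate
Product: 23 caesium (1S,2S,4S)-4-[(tert-butyldimethylsilyl)oxy]-2-[(3S,6E)-8-[(tert-butyldiphenylsilyl)oxy]-6-methyl-2-oxooct-6-en-3-yl]-2,6,6-trimethylcyclohexyl oxalate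
Conditions: CsOH·H2O (1.0 equiv), THF/H2O, 0 °C, short contact; freeze-dry
Reagents that add atoms: caesium hydroxide, [Cs+].[OH-]
Why: One equivalent of hydroxide saponifies only the exposed methyl ester of the oxalate (the other ester is shielded by two quaternary carbons), and the short cold exposure should leave the hindered C9–H next to the ketone untouched.

**Step 13**
Reactants: 23 caesium oxalate; 24 triphenyl(vinyl)phosphonium bromide
Product: 27 (13E)-2-[(tert-butyldimethylsilyl)oxy]-15-[(tert-butyldiphenylsilyl)oxy]-ent-labda-7,13-diene (2S,5R,9R,10R), via C5 radical 25 (not isolated), via phosphonium ylide 26 (not isolated)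
Conditions: Ir[dF(CF3)ppy]2(dtbbpy)PF6 (2 mol%), 24 (3 equiv), dry DMF/DME 1:3 (0.2 M), 4 Å MS, 450 nm LEDs, 60 °C, N2
Reagents that add atoms: triphenyl(vinyl)phosphonium bromide, C=C[P+](c1ccccc1)(c1ccccc1)c1ccccc1.[Br-]
Why: Proposed new method: the photoexcited trivalent iridium complex oxidises the oxalate of 23, loss of two CO2 gives the secondary C5 radical 25, this adds to the electron-poor alkene of 24, and the α-phosphonio radical is reduced by the divalent iridium formed in the first event to ylide 26 (redox-neutral radical–polar crossover). Ylide 26 then closes ring B by an intramolecular Wittig reaction, 6-exo-trig attack of C7 on the C8 carbonyl followed by collapse of the oxaphosphetane, so the new alkene can only be C7=C8. The closest known reactions are the photoredox three-component olefination of vinylphosphonium salts with radicals from carboxylic acids, the oxalate-based Giese reaction of alcohols and the Schweizer annulation; new is the union of an oxalate-derived secondary radical with a ring-closing Wittig step onto a ketone. C5 is the only new stereocentre and is substrate-controlled: the C2 silyloxy group stays equatorial, which places the C9 branch and one C4 methyl axial on the other face, so 24 should approach the planar radical axially and anti to the branch (cis to the C10 methyl), and chair inversion then lets the two trans arms close to the trans-decalin. The step needs the radical to be trapped faster than it abstracts the allylic C12–H (1,5-shift) or is reduced, which three equivalents of the strongly electrophilic 24 at 0.2 M should secure, and it needs the ylide to reach the hindered ketone before protonation, which the dry, base-free medium (the substrate is its own caesium salt) and the six-membered transition state should secure.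

**Step 14**
Reactants: 27 bis-silyl ether
Product: 28 (13E)-ent-labda-7,13-diene-2,15-diol (2S,5R,9R,10R)
Conditions: Bu4NF (4 equiv), THF, 50 °C
Reagents that add atoms: none
Why: Fluoride cleaves both silyl ethers (strong Si–F bond), warming being needed for the axial C2 ether flanked by two syn-axial methyls.

**Step 15**
Reactants: 28 diol; 29 acetic anhydride
Product: 30 (13E)-ent-labda-7,13-diene-2,15-diyl diacetate (2S,5R,9R,10R; 2-OAc cis to the C10 methyl)
Conditions: pyridine, DMAP (cat.), CH2Cl2, rt
Reagents that add atoms: acetic anhydride, CC(=O)OC(C)=O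
Why: DMAP-catalysed acetylation should esterify both the primary allylic and the hindered axial secondary alcohol.

**Compound list**
1 | geraniol | CC(C)=CCC/C(C)=C/CO | starting material
2 | tert-butyl(chloro)diphenylsilane | CC(C)(C)[Si](Cl)(c1ccccc1)c1ccccc1 | starting material
3 | geranyl tert-butyldiphenylsilyl ether | CC(C)=CCC/C(C)=C/CO[Si](c1ccccc1)(c1ccccc1)C(C)(C)C | intermediate
4 | 3-chloroperoxybenzoic acid | OOC(=O)c1cccc(Cl)c1 | starting material
5 | 6,7-epoxygeranyl tert-butyldiphenylsilyl ether (racemic epoxide) | CC1(C)OC1CC/C(C)=C/CO[Si](c1ccccc1)(c1ccccc1)C(C)(C)C | intermediate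
6 | (4E)-6-[(tert-butyldiphenylsilyl)oxy]-4-methylhex-4-enal | O=CCC/C(C)=C/CO[Si](c1ccccc1)(c1ccccc1)C(C)(C)C | intermediate
7 | ethyl (triphenylphosphoranylidene)acetate | CCOC(=O)C=P(c1ccccc1)(c1ccccc1)c1ccccc1 | starting material
8 | ethyl (2E,6E)-8-[(tert-butyldiphenylsilyl)oxy]-6-methylocta-2,6-dienoate | CCOC(=O)/C=C/CC/C(C)=C/CO[Si](c1ccccc1)(c1ccccc1)C(C)(C)C | intermediate
9 | (2E,6E)-8-[(tert-butyldiphenylsilyl)oxy]-6-methylocta-2,6-dien-1-ol | OC/C=C/CC/C(C)=C/CO[Si](c1ccccc1)(c1ccccc1)C(C)(C)C | intermediate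
10 | methyl chloroformate | COC(=O)Cl | starting material
11 | (2E,6E)-8-[(tert-butyldiphenylsilyl)oxy]-6-methylocta-2,6-dien-1-yl methyl carbonate | COC(=O)OC/C=C/CC/C(C)=C/CO[Si](c1ccccc1)(c1ccccc1)C(C)(C)C | intermediate
12 | (4R,6R)-4-hydroxy-2,2,6-trimethylcyclohexan-1-one (actinol) | C[C@@H]1C[C@@H](O)CC(C)(C)C1=O | starting material
13 | tert-butyl(chloro)dimethylsilane | CC(C)(C)[Si](C)(C)Cl | starting material
14 | (4R,6R)-4-[(tert-butyldimethylsilyl)oxy]-2,2,6-trimethylcyclohexan-1-one | C[C@@H]1C[C@@H](O[Si](C)(C)C(C)(C)C)CC(C)(C)C1=O | intermediate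
15 | potassium enolate of 14 (C5–O enolate, C5=C10) | CC1=C([O-])C(C)(C)C[C@H](O[Si](C)(C)C(C)(C)C)C1.[K+] | intermediate
16 | (2S,4S)-4-[(tert-butyldimethylsilyl)oxy]-2-[(3R,6E)-8-[(tert-butyldiphenylsilyl)oxy]-6-methylocta-1,6-dien-3-yl]-2,6,6-trimethylcyclohexan-1-one (C5 ketone, 9R, 10 quaternary, C9 branch trans to C2–O) | CC(C)(C)[Si](c1ccccc1)(c1ccccc1)OC/C=C(\C)CC[C@H](C=C)[C@]1(C)C[C@@H](O[Si](C)(C)C(C)(C)C)CC(C)(C)C1=O | intermediate
17 | (1S,2S,4S)-cyclohexan-1-ol from 16 (C5–OH cis to the C9 branch expected) | CC(C)(C)[Si](c1ccccc1)(c1ccccc1)OC/C=C(\C)CC[C@H](C=C)[C@]1(C)C[C@@H](O[Si](C)(C)C(C)(C)C)CC(C)(C)[C@@H]1O | intermediate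
18 | methyl chlorooxoacetate | COC(=O)C(=O)Cl | starting material
19 | methyl oxalate of 17 | CC(C)(C)[Si](c1ccccc1)(c1ccccc1)OC/C=C(\C)CC[C@H](C=C)[C@]1(C)C[C@@H](O[Si](C)(C)C(C)(C)C)CC(C)(C)[C@@H]1OC(=O)C(=O)OC | intermediate
20 | water | O | starting material
21 | C8 methyl ketone methyl oxalate | CC(C)(C)[Si](c1ccccc1)(c1ccccc1)OC/C=C(\C)CC[C@H](C(C)=O)[C@]1(C)C[C@@H](O[Si](C)(C)C(C)(C)C)CC(C)(C)[C@@H]1OC(=O)C(=O)OC | intermediate
22 | caesium hydroxide monohydrate | O.[Cs+].[OH-] | starting material
23 | caesium oxalate of the C8 methyl ketone | CC(C)(C)[Si](c1ccccc1)(c1ccccc1)OC/C=C(\C)CC[C@H](C(C)=O)[C@]1(C)C[C@@H](O[Si](C)(C)C(C)(C)C)CC(C)(C)[C@@H]1OC(=O)C(=O)[O-].[Cs+] | intermediate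
24 | triphenyl(vinyl)phosphonium bromide | C=C[P+](c1ccccc1)(c1ccccc1)c1ccccc1.[Br-] | starting material
25 | C5 radical | CC(C)(C)[Si](c1ccccc1)(c1ccccc1)OC/C=C(\C)CC[C@H](C(C)=O)[C@]1(C)C[C@@H](O[Si](C)(C)C(C)(C)C)CC(C)(C)[CH]1 | intermediate
26 | phosphonium ylide (C5–C6H2–C7H=PPh3, C6 cis to the C10 methyl) | CC(C)(C)[Si](c1ccccc1)(c1ccccc1)OC/C=C(\C)CC[C@H](C(C)=O)[C@]1(C)C[C@@H](O[Si](C)(C)C(C)(C)C)CC(C)(C)[C@H]1CC=P(c1ccccc1)(c1ccccc1)c1ccccc1 | intermediate
27 | (13E)-2-[(tert-butyldimethylsilyl)oxy]-15-[(tert-butyldiphenylsilyl)oxy]-ent-labda-7,13-diene (2S,5R,9R,10R) | CC(C)(C)[Si](c1ccccc1)(c1ccccc1)OC/C=C(\C)CC[C@@H]1C(C)=CC[C@@H]2C(C)(C)C[C@H](O[Si](C)(C)C(C)(C)C)C[C@@]12C | intermediate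
28 | (13E)-ent-labda-7,13-diene-2,15-diol (2S,5R,9R,10R) | OC/C=C(\C)CC[C@@H]1C(C)=CC[C@@H]2C(C)(C)C[C@H](O)C[C@@]12C | intermediate
29 | acetic anhydride | CC(=O)OC(C)=O | starting material
30 | (13E)-ent-labda-7,13-diene-2,15-diyl diacetate (2S,5R,9R,10R) | CC(=O)OC/C=C(\C)CC[C@@H]1C(C)=CC[C@@H]2C(C)(C)C[C@H](OC(C)=O)C[C@@]12C | target

**Step count and risks**
Total: 15 steps. Longest linear sequence: 14 steps (steps 1–6, then 8–15, from geraniol); step 7 is the one-step ring A branch.

Steps most likely to fail:

1. Step 13 (proposed new method). Possible failures are trapping of the alkoxycarbonyl radical before it loses the second CO2, 1,5-hydrogen transfer from C12–H to the C5 radical, addition to the wrong face of the radical (cis-decalin), protonation of the ylide before ring closure, or epimerisation at C9 next to the ketone. The fallback uses known chemistry, sets out from 16 and comes back at 27. Wacker oxidation of the vinyl group of 16 (PdCl2, Cu(OAc)2, O2, DMA/H2O) would give the C5,C8-diketone F1. Methylenation with Ph3P=CH2 should touch only the C8 carbonyl and give the isopropenyl ketone F2. CH2=CHCH2MgBr adds even to the hindered C5 ketone (six-centre allyl transfer) to give the tertiary homoallylic alcohol F3, either C5 epimer being usable. Ring-closing metathesis with the second-generation Grubbs catalyst joins C7 and C8 as the trisubstituted alkene and gives the decalin-5-ol F4. Acylation with 18 gives the tertiary methyl oxalate F5. Bu3SnH/AIBN deoxygenation (oxalate variant of the Barton–McCombie reaction) then delivers hydrogen to the C5 ring-fusion radical from the face away from the axial C4 and C10 methyls, which should give trans-decalin 27.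

2. Step 8. Possible failures are a mismatch between the ligand and the C2 silyloxy group in choosing the enolate face at C10, linear instead of branched allylation, or O-allylation of the hindered enolate. The fallback sets out from 12 and comes back at 16; it moves the C2 stereocentre behind the allylation so that C10 rests on the catalyst alone. Dess–Martin oxidation of 12 would give (6R)-2,2,6-trimethylcyclohexane-1,4-dione F6. Selective ketalisation of the unhindered C2 carbonyl (ethylene glycol, TsOH) gives the mono-ketal F7, whose enolate is achiral. The same Ir-catalysed allylation with 11 gives the allylated ketal F8, and aqueous acid (1 M HCl, THF) frees the dione F9. LiBH(s-Bu)3 at −78 °C should reduce only the C2 carbonyl, from the face away from the syn-axial C4 and C10 methyls, to give the C2 alcohol F10 (OH cis to the C10 methyl). Silylation with 13 gives 16.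

3. Step 11. Possible failures are slow or non-Markovnikov oxypalladation of the hindered vinyl group beside the ester-bearing ring, and hydrolytic loss of the oxalate in the aqueous medium. The fallback sets out from 16 and comes back at 21; the oxidation is moved to the ketone stage, where no oxalate is present and forcing conditions are tolerated. Wacker oxidation of 16 gives the diketone F1 described above. The C8 ketone alone is masked as the dioxolane F11 with 1,2-bis(trimethylsilyloxy)ethane and catalytic Me3SiOTf, the C5 carbonyl being too hindered to react. LiAlH4 reduces C5 to the alcohol F12, and acylation with 18 gives the ketal oxalate F13. PPTS in wet acetone removes the ketal to give 21.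

**Further compounds**
F1 | step 13 | C5,C8-diketone (Wacker product of 16) | CC(C)(C)[Si](c1ccccc1)(c1ccccc1)OC/C=C(\C)CC[C@H](C(C)=O)[C@]1(C)C[C@@H](O[Si](C)(C)C(C)(C)C)CC(C)(C)C1=O
F2 | step 13 | C9 isopropenyl C5 ketone | CC(C)(C)[Si](c1ccccc1)(c1ccccc1)OC/C=C(\C)CC[C@H](C(C)=C)[C@]1(C)C[C@@H](O[Si](C)(C)C(C)(C)C)CC(C)(C)C1=O
F3 | step 13 | C5 allyl tertiary alcohol (C5 epimers) | CC(C)(C)[Si](c1ccccc1)(c1ccccc1)OC/C=C(\C)CC[C@H](C(C)=C)[C@]1(C)C[C@@H](O[Si](C)(C)C(C)(C)C)CC(C)(C)C1(O)CC=C
F4 | step 13 | bis-silyl ent-labda-7,13-dien-5-ol (C5 epimers) | CC(C)(C)[Si](c1ccccc1)(c1ccccc1)OC/C=C(\C)CC[C@@H]1C(C)=CCC2(O)C(C)(C)C[C@H](O[Si](C)(C)C(C)(C)C)C[C@@]12C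
F5 | step 13 | C5 methyl oxalate of F4 | CC(C)(C)[Si](c1ccccc1)(c1ccccc1)OC/C=C(\C)CC[C@@H]1C(C)=CCC2(OC(=O)C(=O)OC)C(C)(C)C[C@H](O[Si](C)(C)C(C)(C)C)C[C@@]12C
F6 | step 8 | (6R)-2,2,6-trimethylcyclohexane-1,4-dione | C[C@@H]1CC(=O)CC(C)(C)C1=O
F7 | step 8 | 4-ethylene ketal of F6 | C[C@@H]1CC2(OCCO2)CC(C)(C)C1=O
F8 | step 8 | allylated ketal (C2 dioxolane analogue of 16) | CC(C)(C)[Si](c1ccccc1)(c1ccccc1)OC/C=C(\C)CC[C@H](C=C)[C@]1(C)CC2(OCCO2)CC(C)(C)C1=O
F9 | step 8 | allylated C2,C5-dione | CC(C)(C)[Si](c1ccccc1)(c1ccccc1)OC/C=C(\C)CC[C@H](C=C)[C@]1(C)CC(=O)CC(C)(C)C1=O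
F10 | step 8 | C2 alcohol (OH cis to the C10 methyl) | CC(C)(C)[Si](c1ccccc1)(c1ccccc1)OC/C=C(\C)CC[C@H](C=C)[C@]1(C)C[C@@H](O)CC(C)(C)C1=O
F11 | step 11 | C8 dioxolane C5 ketone | CC(C)(C)[Si](c1ccccc1)(c1ccccc1)OC/C=C(\C)CC[C@H](C2(C)OCCO2)[C@]1(C)C[C@@H](O[Si](C)(C)C(C)(C)C)CC(C)(C)C1=O
F12 | step 11 | C8 dioxolane C5 alcohol | CC(C)(C)[Si](c1ccccc1)(c1ccccc1)OC/C=C(\C)CC[C@H](C2(C)OCCO2)[C@]1(C)C[C@@H](O[Si](C)(C)C(C)(C)C)CC(C)(C)[C@@H]1O
F13 | step 11 | C8 dioxolane C5 methyl oxalate | CC(C)(C)[Si](c1ccccc1)(c1ccccc1)OC/C=C(\C)CC[C@H](C2(C)OCCO2)[C@]1(C)C[C@@H](O[Si](C)(C)C(C)(C)C)CC(C)(C)[C@@H]1OC(=O)C(=O)OC
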